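**Retrosynthetic overview**

- The strategy rests on ring A being a phloroglucinol unit: O1, 5-O and 7-O are mutually meta. In a 3,5-dioxygenated phenoxy precursor the two carbons ortho to the ether oxygen (future C4a and C8) are therefore equivalent, and each is activated by three oxygens (ortho, ortho, para).
- Last disconnection: the three phenols are unmasked from benzyl ethers (BCl3, pentamethylbenzene).
- Key disconnection: C4–C4a of pyranone ring C, by intramolecular Friedel–Crafts acylation of a (Z)-3-aryloxy-2-arylacrylic acid onto ring A.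
- The acid comes from 3,5-bis(benzyloxy)phenol and the enol tosylate of an α-formyl arylacetate (O1–C2 bond). The arylacetate comes from Pd-catalysed enolate arylation of 7-(benzyloxy)-6-bromo-2,2-dimethyl-2H-chromene.
- Ring order: the dimethylpyran ring on ring B first (from 4-bromoresorcinol and 3-methylbut-2-enoic acid via the chromanone), ring A purchased, ring C last.

Key step: step 9

Remark on geometry: the enol, enol tosylate, aryloxyacrylate and acid are drawn as Z isomers, as chelation-controlled sulfonylation and stereoretentive vinylic substitution should give. The geometry is not critical, because E and Z acyl chlorides interconvert under the ring-closure conditions.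

Remark on stereochemistry: the target has no stereocentre. The chroman-4-ol passed through in step 3 is racemic and loses its stereocentre in the same step.

Isoflavone numbering is used for the target (O1, C2, C3, C4, C4a, C5–C8, C8a).

**Route**

Step 1
Reactants: 1 4-bromoresorcinol; 2 3-methylbut-2-enoic acid
Product: 3 6-bromo-7-hydroxy-2,2-dimethylchroman-4-one
Conditions: P2O5 in MeSO3H, 70 °C
Reagents that add atoms: none
Why: Friedel–Crafts acylation by the activated acid goes to C6 of the resorcinol (ortho to one hydroxyl, para to the other, C4 blocked by bromine, C2 hindered), and the ortho hydroxyl then closes the ring by oxa-Michael addition to the enone, the standard chromanone synthesis from resorcinols.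

Step 2
Reactants: 3 6-bromo-7-hydroxy-2,2-dimethylchroman-4-one
Product: 4 7-(benzyloxy)-6-bromo-2,2-dimethylchroman-4-one
Conditions: BnBr, K2CO3, DMF, rt
Reagents that add atoms: benzyl bromide, BrCc1ccccc1
Why: Williamson etherification of the acidic 7-hydroxyl (para to the ketone) should be clean, and benzyl is kept because it tolerates the later hydride, base, palladium and acyl chloride steps.

Step 3
Reactants: 4 7-(benzyloxy)-6-bromo-2,2-dimethylchroman-4-one
Product: 6 7-(benzyloxy)-6-bromo-2,2-dimethyl-2H-chromene, via chroman-4-ol 5 (not isolated)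
Conditions: NaBH4, MeOH/THF, 0 °C; aqueous work-up; then p-TsOH·H2O (cat.), toluene, 80 °C
Reagents that add atoms: none
Why: NaBH4 reduces the aryl ketone to the benzylic alcohol, which loses water under acid catalysis (E1 dehydration through a cation stabilised by the ring oxygen and the para benzyloxy group), the usual chromanone-to-chromene sequence.

Step 4
Reactants: 6 7-(benzyloxy)-6-bromo-2,2-dimethyl-2H-chromene
Product: 7 ethyl 2-[7-(benzyloxy)-2,2-dimethyl-2H-chromen-6-yl]acetate
Conditions: BrZnCH2CO2Et (from ethyl bromoacetate and TMSCl-activated Zn dust, THF), Pd2(dba)3 (cat.), XPhos (cat.), THF, 65 °C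
Reagents that add atoms: ethyl bromoacetate, CCOC(=O)CBr
Why: Palladium-catalysed α-arylation of an ester zinc enolate (Reformatsky reagent in a Negishi-type coupling) proceeds by oxidative addition of the aryl bromide to zerovalent palladium carrying the bulky phosphine, transmetalation and reductive elimination, without strong base, so Claisen self-condensation and double arylation are not expected.

Step 5
Reactants: 7 ethyl 2-[7-(benzyloxy)-2,2-dimethyl-2H-chromen-6-yl]acetate
Product: 8 ethyl (Z)-2-[7-(benzyloxy)-2,2-dimethyl-2H-chromen-6-yl]-3-hydroxyprop-2-enoate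
Conditions: NaH, HCO2Et, EtOH (cat.), THF, 0 °C to rt; then dilute HCl, 0 °C
Reagents that add atoms: ethyl formate, CCOC=O
Why: Crossed Claisen condensation of the arylacetate enolate with non-enolisable ethyl formate is driven by formation of the stabilised sodium enolate, and acidification gives the hydrogen-bonded Z enol.

Step 6
Reactants: 8 ethyl (Z)-2-[7-(benzyloxy)-2,2-dimethyl-2H-chromen-6-yl]-3-hydroxyprop-2-enoate
Product: 9 ethyl (Z)-2-[7-(benzyloxy)-2,2-dimethyl-2H-chromen-6-yl]-3-(tosyloxy)prop-2-enoate
Conditions: TsCl, TMEDA, LiCl, MeCN, 0 °C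
Reagents that add atoms: p-toluenesulfonyl chloride, Cc1ccc(cc1)S(Cl)(=O)=O
Why: O-Sulfonylation of the lithium-chelated enolate, in which the enolate oxygen and the ester are held cis, should give the Z enol tosylate, a known chelation-controlled enol tosylation of α-formyl esters.

Step 7
Reactants: 9 ethyl (Z)-2-[7-(benzyloxy)-2,2-dimethyl-2H-chromen-6-yl]-3-(tosyloxy)prop-2-enoate; 10 3,5-bis(benzyloxy)phenol
Product: 11 ethyl (Z)-3-[3,5-bis(benzyloxy)phenoxy]-2-[7-(benzyloxy)-2,2-dimethyl-2H-chromen-6-yl]prop-2-enoate
Conditions: Cs2CO3, MeCN, 0 °C to rt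
Reagents that add atoms: none
Why: Nucleophilic vinylic substitution by addition–elimination: the phenoxide adds to the β-carbon and tosylate leaves from the ester enolate faster than bond rotation, so the Z geometry should be retained, and the fast elimination makes O-attack irreversible.

Step 8
Reactants: 11 ethyl (Z)-3-[3,5-bis(benzyloxy)phenoxy]-2-[7-(benzyloxy)-2,2-dimethyl-2H-chromen-6-yl]prop-2-enoate
Product: 12 (Z)-3-[3,5-bis(benzyloxy)phenoxy]-2-[7-(benzyloxy)-2,2-dimethyl-2H-chromen-6-yl]acrylic acid
Conditions: LiOH·H2O, THF/H2O, 40 °C; then 1 M HCl to pH 3, 0 °C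
Reagents that add atoms: lithium hydroxide, [Li+].[OH-]
Why: Saponification of the ethyl ester in an alcohol-free medium (no alkoxide that could exchange the aryloxy group) followed by careful acidification should give the acid, as is routine for 3-aryloxyacrylates.

Step 9
Reactants: 12 (Z)-3-[3,5-bis(benzyloxy)phenoxy]-2-[7-(benzyloxy)-2,2-dimethyl-2H-chromen-6-yl]acrylic acid
Product: 14 5,7-bis(benzyloxy)-3-[7-(benzyloxy)-2,2-dimethyl-2H-chromen-6-yl]-4H-chromen-4-one, via acyl chloride 13 (not isolated)
Conditions: (COCl)2, DMF (cat.), CH2Cl2, 0 °C; evaporate; then ZnCl2 (1 M in Et2O), 2,6-di-tert-butyl-4-methylpyridine, CH2Cl2, 0 °C to rt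
Reagents that add atoms: none
Why: Oxalyl chloride with catalytic DMF converts acid 12 into acyl chloride 13, which ZnCl2 polarises toward an acylium ion that the enol ether oxygen stabilises as an oxocarbenium–ketene. The ring A carbon ortho to the aryl ether oxygen and to one benzyloxy group and para to the other attacks the acyl carbon, and loss of a proton restores the arene; this is an intramolecular Friedel–Crafts acylation, the established way from 3-aryloxyacrylic acids to chromones. Pyranone ring C closes in a 6-exo-trig mode onto the acyl chloride carbonyl (6-exo-dig if the free acylium reacts), forming C4–C4a. No stereocentre is formed. The step needs site selectivity on ring A and a cis relation of acyl group and aryloxy oxygen: the two ortho carbons are equivalent by the local symmetry of the ring and the para carbon cannot be reached, while the Z geometry of 12 already places the groups cis and any E isomer equilibrates through the single-bond character of C2–C3 in the oxocarbenium–ketene form. The triple oxygen activation of the attacked carbon allows 0 °C and a weak Lewis acid, with the hindered pyridine taking up HCl, so the chromene and the benzyl ethers should survive.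

Step 10
Reactants: 14 5,7-bis(benzyloxy)-3-[7-(benzyloxy)-2,2-dimethyl-2H-chromen-6-yl]-4H-chromen-4-one
Product: 15 Eriosemaone D
Conditions: BCl3 (1 M in CH2Cl2), pentamethylbenzene, CH2Cl2, −78 °C; then CHCl3/MeOH quench, aqueous work-up
Reagents that add atoms: none
Why: BCl3 coordinates the ether oxygens and cleaves the benzyl–oxygen bonds at low temperature while pentamethylbenzene traps each benzyl cation by Friedel–Crafts alkylation, so the electron-rich rings and the chromene alkene are not benzylated and no hydrogenation is needed.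

**Compound list**

1 | 4-bromoresorcinol | Oc1ccc(Br)c(O)c1 | starting material
2 | 3-methylbut-2-enoic acid | CC(C)=CC(=O)O | starting material
3 | 6-bromo-7-hydroxy-2,2-dimethylchroman-4-one | CC1(C)CC(=O)c2cc(Br)c(O)cc2O1 | intermediate
4 | 7-(benzyloxy)-6-bromo-2,2-dimethylchroman-4-one | CC1(C)CC(=O)c2cc(Br)c(OCc3ccccc3)cc2O1 | intermediate
5 | 7-(benzyloxy)-6-bromo-2,2-dimethylchroman-4-ol (racemic) | CC1(C)CC(O)c2cc(Br)c(OCc3ccccc3)cc2O1 | intermediate
6 | 7-(benzyloxy)-6-bromo-2,2-dimethyl-2H-chromene | CC1(C)C=Cc2cc(Br)c(OCc3ccccc3)cc2O1 | intermediate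
7 | ethyl 2-[7-(benzyloxy)-2,2-dimethyl-2H-chromen-6-yl]acetate | CCOC(=O)Cc1cc2C=CC(C)(C)Oc2cc1OCc1ccccc1 | intermediate
8 | ethyl (Z)-2-[7-(benzyloxy)-2,2-dimethyl-2H-chromen-6-yl]-3-hydroxyprop-2-enoate | CCOC(=O)/C(c1cc2C=CC(C)(C)Oc2cc1OCc1ccccc1)=C\O | intermediate
9 | ethyl (Z)-2-[7-(benzyloxy)-2,2-dimethyl-2H-chromen-6-yl]-3-(tosyloxy)prop-2-enoate | CCOC(=O)/C(c1cc2C=CC(C)(C)Oc2cc1OCc1ccccc1)=C\OS(=O)(=O)c1ccc(C)cc1 | intermediate
10 | 3,5-bis(benzyloxy)phenol | Oc1cc(OCc2ccccc2)cc(OCc2ccccc2)c1 | starting material
11 | ethyl (Z)-3-[3,5-bis(benzyloxy)phenoxy]-2-[7-(benzyloxy)-2,2-dimethyl-2H-chromen-6-yl]prop-2-enoate | CCOC(=O)/C(c1cc2C=CC(C)(C)Oc2cc1OCc1ccccc1)=C\Oc1cc(OCc2ccccc2)cc(OCc2ccccc2)c1 | intermediate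
12 | (Z)-3-[3,5-bis(benzyloxy)phenoxy]-2-[7-(benzyloxy)-2,2-dimethyl-2H-chromen-6-yl]acrylic acid | OC(=O)/C(c1cc2C=CC(C)(C)Oc2cc1OCc1ccccc1)=C\Oc1cc(OCc2ccccc2)cc(OCc2ccccc2)c1 | intermediate
13 | (Z)-3-[3,5-bis(benzyloxy)phenoxy]-2-[7-(benzyloxy)-2,2-dimethyl-2H-chromen-6-yl]acryloyl chloride | ClC(=O)/C(c1cc2C=CC(C)(C)Oc2cc1OCc1ccccc1)=C\Oc1cc(OCc2ccccc2)cc(OCc2ccccc2)c1 | intermediate
14 | 5,7-bis(benzyloxy)-3-[7-(benzyloxy)-2,2-dimethyl-2H-chromen-6-yl]-4H-chromen-4-one | O=c1c(-c2cc3C=CC(C)(C)Oc3cc2OCc2ccccc2)coc2cc(OCc3ccccc3)cc(OCc3ccccc3)c12 | intermediate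
15 | Eriosemaone D | CC1(C)C=Cc2cc(-c3coc4cc(O)cc(O)c4c3=O)c(O)cc2O1 | target

**Totals and risks**

Total step count: 10. Longest linear sequence: 10 steps (1 to 15).

Steps most likely to fail:

Step 9 (key ring closure). The chromene may be attacked by acid during acyl chloride formation or ring closure (hydrochlorination or cationic oligomerisation of the C3=C4 alkene of the pyran ring), or intermolecular acylation may outrun the closure. The fallback forms the C3–C1' bond instead of C4–C4a and uses known isoflavone chemistry. It sets out from 6 and comes back at 14. Miyaura borylation of 6 (bis(pinacolato)diboron, PdCl2(dppf), KOAc, dioxane, 90 °C) should give 2-[7-(benzyloxy)-2,2-dimethyl-2H-chromen-6-yl]-4,4,5,5-tetramethyl-1,3,2-dioxaborolane F1. Separately, commercially available 1-[2,4-bis(benzyloxy)-6-hydroxyphenyl]ethan-1-one F2 is condensed with N,N-dimethylformamide dimethyl acetal (toluene, 90 °C) to (E)-1-[2,4-bis(benzyloxy)-6-hydroxyphenyl]-3-(dimethylamino)prop-2-en-1-one F3. Iodine in CHCl3 at rt should cyclise this to 5,7-bis(benzyloxy)-3-iodo-4H-chromen-4-one F4. Suzuki–Miyaura coupling of F1 with F4 (Pd(OAc)2, SPhos, K3PO4, dioxane/H2O, 80 °C) should then give 14.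

Step 7 (vinylic substitution). The phenoxide may attack sulfur instead of the β-carbon (sulfonyl transfer that returns the enolate and consumes the phenol), or the ambident phloroglucinol-type phenoxide may react through carbon. The fallback replaces the sulfonate by a halide, so no sulfonyl centre is present. It sets out from 8 and comes back at 11. Vilsmeier-type chlorination of 8 ((COCl)2, DMF, CH2Cl2, 0 °C) should give ethyl (Z)-3-chloro-2-[7-(benzyloxy)-2,2-dimethyl-2H-chromen-6-yl]prop-2-enoate F5. Substitution with phenol 10 under DABCO catalysis (K2CO3, DABCO cat., DMF, rt), through a vinylammonium salt, should give 11; the alkene geometry again does not matter.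

Step 10 (debenzylation). The Lewis acid may open the 2,2-dimethylpyran ring at the C2–O bond, or HCl or a benzyl cation may add across the chromene C3=C4 alkene. The fallback avoids Lewis acid altogether and restores the alkene afterwards. It sets out from 14 and comes back at 15. Hydrogenolysis (H2, Pd/C, EtOAc/MeOH, rt, stopped once the benzyl groups are gone) should remove the three benzyl groups and saturate the chromene alkene, giving 5,7-dihydroxy-3-(7-hydroxy-2,2-dimethylchroman-6-yl)-4H-chromen-4-one F6. Acetylation (Ac2O, pyridine, DMAP) should give 3-(7-acetoxy-2,2-dimethylchroman-6-yl)-4-oxo-4H-chromene-5,7-diyl diacetate F7, in which the free 2'-hydroxyl can no longer cyclise oxidatively onto C2. DDQ in refluxing dioxane should dehydrogenate the chroman (hydride abstraction at the benzylic carbon ortho to the ring oxygen) to 3-(7-acetoxy-2,2-dimethyl-2H-chromen-6-yl)-4-oxo-4H-chromene-5,7-diyl diacetate F8. K2CO3 in MeOH at rt should then give 15.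

**Further compounds**

F1 | step 9 | 2-[7-(benzyloxy)-2,2-dimethyl-2H-chromen-6-yl]-4,4,5,5-tetramethyl-1,3,2-dioxaborolane | CC1(C)C=Cc2cc(B3OC(C)(C)C(C)(C)O3)c(OCc3ccccc3)cc2O1
F2 | step 9 | 1-[2,4-bis(benzyloxy)-6-hydroxyphenyl]ethan-1-one (purchased) | CC(=O)c1c(O)cc(OCc2ccccc2)cc1OCc1ccccc1
F3 | step 9 | (E)-1-[2,4-bis(benzyloxy)-6-hydroxyphenyl]-3-(dimethylamino)prop-2-en-1-one | CN(C)/C=C/C(=O)c1c(O)cc(OCc2ccccc2)cc1OCc1ccccc1
F4 | step 9 | 5,7-bis(benzyloxy)-3-iodo-4H-chromen-4-one | O=c1c(I)coc2cc(OCc3ccccc3)cc(OCc3ccccc3)c12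
F5 | step 7 | ethyl (Z)-3-chloro-2-[7-(benzyloxy)-2,2-dimethyl-2H-chromen-6-yl]prop-2-enoate | CCOC(=O)/C(c1cc2C=CC(C)(C)Oc2cc1OCc1ccccc1)=C\Cl
F6 | step 10 | 5,7-dihydroxy-3-(7-hydroxy-2,2-dimethylchroman-6-yl)-4H-chromen-4-one | CC1(C)CCc2cc(-c3coc4cc(O)cc(O)c4c3=O)c(O)cc2O1
F7 | step 10 | 3-(7-acetoxy-2,2-dimethylchroman-6-yl)-4-oxo-4H-chromene-5,7-diyl diacetate | CC(=O)Oc1cc2OC(C)(C)CCc2cc1-c1coc2cc(OC(C)=O)cc(OC(C)=O)c2c1=O
F8 | step 10 | 3-(7-acetoxy-2,2-dimethyl-2H-chromen-6-yl)-4-oxo-4H-chromene-5,7-diyl diacetate | CC(=O)Oc1cc2OC(C)(C)C=Cc2cc1-c1coc2cc(OC(C)=O)cc(OC(C)=O)c2c1=O
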